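**Retrosynthetic overview**
- Last step: Schenck ene reaction (singlet oxygen) on the C7=C8 E-alkene of the macrocyclic epoxy-lactone gives the C8 hydroperoxide and the 6E alkene.
- 14-membered ring (formed third): C6–C7 sp3–sp2 bond by an intramolecular CuH/Pd hydroalkenylation of a vinyl carbinol with an E-alkenyl bromide.
- Open chain: C12–C13 bond by B-alkyl Suzuki coupling of a vinyl lactone with a bromo-iodo diene, then Shi epoxidation (oxirane formed second).
- Lactone fragment (δ-lactone formed first): Rh-catalysed vinyl conjugate addition to 5,6-dihydropyran-2-one, α-methylation, ring opening, Wittig, Sharpless epoxidation, epoxide-opening relactonisation with inversion at C3.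
- Diene linchpin from pent-4-yn-1-ol: carboalumination/bromination, alkyne homologation and methylation, hydrozirconation/iodination.

Convention (one line): cembrane numbering is used for the skeleton (C1 = ring CH carrying the C15–C17 propanoate arm, C3 = lactone O–CH, C4 = carbinol C, C8 = hydroperoxide C, C11/C12 = epoxide); the target as drawn is (1R,3R,4S,6E,8S,11S,12S,15S).

**Route**

Step 1
Reactants: 1 5,6-dihydro-2H-pyran-2-one; 2 potassium vinyltrifluoroborate
Product: 3 (4R)-4-ethenyloxan-2-one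
Conditions: [Rh(cod)2]BF4 (3 mol %), (R)-BINAP (3.3 mol %), toluene/H2O 4:1, 100 °C
Reagents that add atoms: none
Why: Hayashi–Miyaura rhodium-catalysed asymmetric 1,4-addition, in which the (R)-BINAP–Rh–vinyl species adds to one enantioface of the enoate and sets C1 (the antipodal ligand is known to give (S)-4-aryl lactones from this enoate).

Step 2
Reactants: 3 (4R)-4-ethenyloxan-2-one
Product: 5 (3S,4S)-4-ethenyl-3-methyloxan-2-one, via lithium enolate 4 (not isolated)
Conditions: LiN(iPr)2, THF, −78 °C; MeI, −78 → −40 °C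
Reagents that add atoms: iodomethane (CI)
Why: Kinetic enolate alkylation occurs anti to the adjacent vinyl group, giving the trans-3,4 (also thermodynamic, diequatorial) lactone and setting C15.

Step 3
Reactants: 5 (3S,4S)-4-ethenyl-3-methyloxan-2-one
Product: 7 prop-2-en-1-yl (2S,3S)-3-ethenyl-5-hydroxy-2-methylpentanoate, via potassium carboxylate 6 (not isolated)
Conditions: KOH (1.05 equiv), THF/H2O, 0 °C → rt; evaporate; allyl bromide, DMF, rt
Reagents that add atoms: potassium hydroxide ([K+].[OH-]); allyl bromide (C=CCBr)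
Why: Saponification by acyl–oxygen cleavage and carboxylate O-alkylation touch no stereocentre, free the primary alcohol (future C3) and mask the acid as an allyl ester removable under neutral conditions.

Step 4
Reactants: 7 prop-2-en-1-yl (2S,3S)-3-ethenyl-5-hydroxy-2-methylpentanoate
Product: 8 prop-2-en-1-yl (2S,3S)-3-ethenyl-2-methyl-5-oxopentanoate
Conditions: Dess–Martin periodinane, CH2Cl2, rt
Reagents that add atoms: none
Why: Dess–Martin oxidation of the primary alcohol gives the aldehyde under non-basic conditions, so the ester α- and β-stereocentres are not epimerised.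

Step 5
Reactants: 9 bromoethane
Product: 10 ethyltriphenylphosphonium bromide
Conditions: PPh3, toluene, 100 °C (sealed tube)
Reagents that add atoms: triphenylphosphine (c1ccc(cc1)P(c1ccccc1)c1ccccc1)
Why: SN2 quaternisation of the phosphine by a primary bromide.

Step 6
Reactants: 10 ethyltriphenylphosphonium bromide; 11 ethyl formate
Product: 13 2-(triphenyl-λ5-phosphanylidene)propanal, via ethylidene ylide 12 (not isolated)
Conditions: KOtBu (2.1 equiv), THF, 0 °C; then 11, 0 °C → rt
Reagents that add atoms: none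
Why: Ylide C-acylation: the ylide is formylated by the formate and the acylphosphonium salt is deprotonated by the second equivalent of base to the stabilised formyl ylide.

Step 7
Reactants: 8 prop-2-en-1-yl (2S,3S)-3-ethenyl-2-methyl-5-oxopentanoate; 13 2-(triphenyl-λ5-phosphanylidene)propanal
Product: 15 prop-2-en-1-yl (2S,3S,5E)-3-ethenyl-7-hydroxy-2,6-dimethylhept-5-enoate, via enal 14 (not isolated)
Conditions: toluene, 90 °C; then MeOH, CeCl3·7H2O, NaBH4, −20 °C
Reagents that add atoms: none
Why: Wittig olefination with the stabilised ylide is E-selective (chain trans to CHO, defining the C3=C4 geometry) and Luche 1,2-reduction in the same flask gives the allylic alcohol without touching the ester.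

Step 8
Reactants: 15 prop-2-en-1-yl (2S,3S,5E)-3-ethenyl-7-hydroxy-2,6-dimethylhept-5-enoate
Product: 16 prop-2-en-1-yl (2S,3S)-3-{[(2S,3S)-3-(hydroxymethyl)-3-methyloxiran-2-yl]methyl}-2-methylpent-4-enoate
Conditions: Ti(OiPr)4 (10 mol %), L-(+)-diethyl tartrate (12 mol %), tBuOOH, 4 Å MS, CH2Cl2, −20 °C
Reagents that add atoms: tert-butyl hydroperoxide (CC(C)(C)OO)
Why: Sharpless asymmetric epoxidation, where the L-(+)-tartrate catalyst gives the (2S,3S)-epoxy alcohol from an E-allylic alcohol, setting C4 (S) and C3 (S, inverted in the next step) while the isolated vinyl and allyl groups are inert.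

Step 9
Reactants: 16 prop-2-en-1-yl (2S,3S)-3-{[(2S,3S)-3-(hydroxymethyl)-3-methyloxiran-2-yl]methyl}-2-methylpent-4-enoate
Product: 18 (3S,4S,6R)-6-[(2S)-1,2-dihydroxypropan-2-yl]-4-ethenyl-3-methyloxan-2-one, via epoxy acid 17 (not isolated)
Conditions: Pd(PPh3)4 (5 mol %), pyrrolidine, CH2Cl2, 0 °C; then Ti(OiPr)4 (1.2 equiv), CH2Cl2, rt
Reagents that add atoms: none
Why: Zerovalent-palladium-catalysed deallylation frees the acid under neutral conditions, and titanium-templated opening of the 2,3-epoxy alcohol at its C-3 (6-exo SN2, inversion) closes the δ-lactone, so C3 becomes R and anti to the untouched C4 carbinol.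

Step 10
Reactants: 18 (3S,4S,6R)-6-[(2S)-1,2-dihydroxypropan-2-yl]-4-ethenyl-3-methyloxan-2-one
Product: 19 (3S,4S,6R)-6-[(2S)-1,2-bis(triethylsilyloxy)propan-2-yl]-4-ethenyl-3-methyloxan-2-one
Conditions: Et3SiOTf, 2,6-lutidine, CH2Cl2, −78 → 0 °C
Reagents that add atoms: triethylsilyl trifluoromethanesulfonate (CC[Si](CC)(CC)OS(=O)(=O)C(F)(F)F)
Why: Silylation of both hydroxyls removes O–H groups before the organoboron, ylide and copper hydride steps, and the primary silyl ether can later be oxidised directly.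

Step 11
Reactants: 20 pent-4-yn-1-ol
Product: 22 (4E)-5-bromo-4-methylpent-4-en-1-ol, via alkenylalane 21 (not isolated)
Conditions: AlMe3, Cp2ZrCl2 (20 mol %), CH2Cl2, 0 °C → rt; then NBS, THF, −30 °C
Reagents that add atoms: trimethylaluminium (C[Al](C)C); N-bromosuccinimide (O=C1CCC(=O)N1Br)
Why: Zirconium-catalysed Negishi carboalumination adds Me–Al syn across the terminal alkyne (methyl to the internal carbon) and brominolysis of the C–Al bond with retention gives the E-bromoalkene (C7=C8 geometry).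

Step 12
Reactants: 22 (4E)-5-bromo-4-methylpent-4-en-1-ol
Product: 23 (4E)-5-bromo-4-methylpent-4-enal
Conditions: Dess–Martin periodinane, CH2Cl2, rt
Reagents that add atoms: none
Why: Dess–Martin oxidation of a primary alcohol; the alkenyl bromide is inert.

Step 13
Reactants: 23 (4E)-5-bromo-4-methylpent-4-enal
Product: 24 (1E)-1-bromo-2-methylhex-1-en-5-yne
Conditions: dimethyl (1-diazo-2-oxopropyl)phosphonate, K2CO3, MeOH, 0 °C → rt
Reagents that add atoms: dimethyl (1-diazo-2-oxopropyl)phosphonate (COP(=O)(OC)C(=[N+]=[N-])C(C)=O)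
Why: Ohira–Bestmann (Seyferth–Gilbert) homologation turns the aldehyde into the terminal alkyne under mild base that leaves the alkenyl bromide intact.

Step 14
Reactants: 24 (1E)-1-bromo-2-methylhex-1-en-5-yne
Product: 26 (1E)-1-bromo-2-methylhept-1-en-5-yne, via lithium acetylide 25 (not isolated)
Conditions: LiN(iPr)2 (1.05 equiv), THF, −78 °C; MeI, DMPU, −78 → 0 °C
Reagents that add atoms: iodomethane (CI)
Why: The terminal alkyne C–H is by far the most acidic site, and SN2 methylation of the acetylide gives the 2-alkyne.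

Step 15
Reactants: 26 (1E)-1-bromo-2-methylhept-1-en-5-yne
Product: 28 (1E,5E)-1-bromo-6-iodo-2-methylhepta-1,5-diene, via alkenylzirconocene 27 (not isolated)
Conditions: Cp2Zr(H)Cl (2.5 equiv), THF, 45 °C; then I2, 0 °C
Reagents that add atoms: iodine (II)
Why: Hydrozirconation (syn addition) with excess Cp2Zr(H)Cl equilibrates to the isomer with Zr on the methyl-bearing carbon and iodinolysis with retention gives the E-2-iodo-2-alkene, the trisubstituted bromoalkene being inert.

Step 16
Reactants: 19 (3S,4S,6R)-6-[(2S)-1,2-bis(triethylsilyloxy)propan-2-yl]-4-ethenyl-3-methyloxan-2-one; 28 (1E,5E)-1-bromo-6-iodo-2-methylhepta-1,5-diene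
Product: 30 (3S,4R,6R)-4-[(3E,7E)-8-bromo-3,7-dimethylocta-3,7-dien-1-yl]-3-methyl-6-[(2S)-1,2-bis(triethylsilyloxy)propan-2-yl]oxan-2-one, via alkylborane 29 (not isolated)
Conditions: 9-BBN, THF, rt; then 28, Pd(dppf)Cl2 (5 mol %), AsPh3, K3PO4, DMF/H2O, rt
Reagents that add atoms: none
Why: B-alkyl Suzuki–Miyaura coupling: anti-Markovnikov hydroboration of the vinyl group, then coupling at the alkenyl iodide with retention of the E geometry (C11=C12), oxidative addition to C–I being much faster than to the hindered C–Br that is kept for ring closure.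

Step 17
Reactants: 30 (3S,4R,6R)-4-[(3E,7E)-8-bromo-3,7-dimethylocta-3,7-dien-1-yl]-3-methyl-6-[(2S)-1,2-bis(triethylsilyloxy)propan-2-yl]oxan-2-one
Product: 31 (3S,4R,6R)-4-{2-[(2S,3S)-3-[(3E)-4-bromo-3-methylbut-3-en-1-yl]-2-methyloxiran-2-yl]ethyl}-3-methyl-6-[(2S)-1,2-bis(triethylsilyloxy)propan-2-yl]oxan-2-one
Conditions: L-fructose-derived Shi ketone (30 mol %), Oxone (2KHSO5·KHSO4·K2SO4), K2CO3, Bu4NHSO4, MeCN/dimethoxymethane/aq. buffer (pH 10), 0 °C
Reagents that add atoms: potassium peroxymonosulfate ([K+].[O-]S(=O)(=O)OO)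
Why: Shi asymmetric epoxidation (chiral dioxirane, spiro transition state) of the only electron-rich trisubstituted alkene, the L-fructose-derived ketone giving the (S,S)-epoxide (C11, C12) under reagent control while the bromoalkene is deactivated.

Step 18
Reactants: 31 (3S,4R,6R)-4-{2-[(2S,3S)-3-[(3E)-4-bromo-3-methylbut-3-en-1-yl]-2-methyloxiran-2-yl]ethyl}-3-methyl-6-[(2S)-1,2-bis(triethylsilyloxy)propan-2-yl]oxan-2-one
Product: 33 (3S,4R,6R)-4-{2-[(2S,3S)-3-[(3E)-4-bromo-3-methylbut-3-en-1-yl]-2-methyloxiran-2-yl]ethyl}-3-methyl-6-[(2S)-2-(triethylsilyloxy)but-3-en-2-yl]oxan-2-one, via aldehyde 32 (not isolated)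
Conditions: (COCl)2, DMSO, CH2Cl2, −78 → −30 °C; Et3N; then Ph3P=CH2 (from MePPh3Br, NaN(SiMe3)2), THF, −78 → 0 °C
Reagents that add atoms: methyltriphenylphosphonium bromide (C[P+](c1ccccc1)(c1ccccc1)c1ccccc1.[Br-])
Why: Swern conditions oxidise a primary triethylsilyl ether directly to the aldehyde (the tertiary silyl ether is untouched) and in-situ Wittig methylenation of the non-enolisable α-silyloxy aldehyde installs the C5=C6 vinyl group.

Step 19
Reactants: 33 (3S,4R,6R)-4-{2-[(2S,3S)-3-[(3E)-4-bromo-3-methylbut-3-en-1-yl]-2-methyloxiran-2-yl]ethyl}-3-methyl-6-[(2S)-2-(triethylsilyloxy)but-3-en-2-yl]oxan-2-one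
Product: 35 (1R,3R,4S,7E,11S,12S,15S)-11,12-epoxy-4-hydroxycembr-7-en-16,3-olide, via silyl ether macrocycle 34 (not isolated)
Conditions: Cu(OAc)2 (10 mol %), DTBM-SEGPHOS (11 mol %), [Pd(cinnamyl)Cl]2 (5 mol %), BrettPhos (11 mol %), MeSiH(OMe)2, NaOSiMe3, THF, 45 °C, slow addition to 2 mM; then Bu4NF, AcOH, THF, rt
Reagents that add atoms: none
Why: Proposed new method: ring-closing anti-Markovnikov hydroalkenylation by dual catalysis — a phosphine-ligated monovalent copper hydride (from Cu(OAc)2 and the silane) adds across the terminal C5=C6 vinyl group to give a primary alkylcopper at C6 (oxygen is γ, so no β-elimination), zerovalent palladium inserts into the C7–Br bond with retention of the E geometry, alkyl transfer from copper to divalent palladium and reductive elimination form the C6–C7 sp3–sp2 bond and the 14-membered ring under high dilution, and NaOSiMe3 with the silane regenerates the copper hydride; the closest known reaction types are the intermolecular CuH/Pd co-catalysed anti-Markovnikov hydroarylation of terminal alkenes with aryl bromides and the B-alkyl Suzuki macrocyclisation, and the former has not been shown for an alkenyl bromide or in a ring-closing mode; no stereocentre is formed and fluoride then frees the C4 hydroxyl.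

Step 20
Reactants: 35 (1R,3R,4S,7E,11S,12S,15S)-11,12-epoxy-4-hydroxycembr-7-en-16,3-olide
Product: 36 (1R,3R,4S,6E,8S,11S,12S,15S)-11,12-epoxy-8-hydroperoxy-4-hydroxycembr-6-en-16,3-olide
Conditions: O2, tetraphenylporphyrin (1 mol %), hν (white LED), CH2Cl2, −20 °C; HPLC
Reagents that add atoms: dioxygen (O=O)
Why: Schenck ene reaction in which singlet oxygen adds suprafacially to the exposed peripheral face of the E-trisubstituted alkene, bonds to C8 and abstracts an allylic H from C6 on the more crowded side to give the tertiary hydroperoxide and the 6E alkene, so C8 is set by substrate (macrocycle) control only and the C8 epimer and the C7-hydroperoxy exo-methylene regioisomer must be removed by HPLC.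

**Compound list**

1 | 5,6-dihydro-2H-pyran-2-one | O=C1C=CCCO1 | starting material
2 | potassium vinyltrifluoroborate | [K+].C=C[B-](F)(F)F | starting material
3 | (4R)-4-ethenyloxan-2-one | O=C1C[C@H](C=C)CCO1 | intermediate
4 | lithium (4S)-4-ethenyl-5,6-dihydro-4H-pyran-2-olate (enolate of 3, not isolated) | [Li+].[O-]C1=C[C@H](C=C)CCO1 | intermediate
5 | (3S,4S)-4-ethenyl-3-methyloxan-2-one | C[C@@H]1C(=O)OCC[C@H]1C=C | intermediate
6 | potassium (2S,3S)-3-ethenyl-5-hydroxy-2-methylpentanoate (not isolated) | [K+].C[C@@H]([C@@H](CCO)C=C)C([O-])=O | intermediate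
7 | prop-2-en-1-yl (2S,3S)-3-ethenyl-5-hydroxy-2-methylpentanoate | C[C@@H]([C@@H](CCO)C=C)C(=O)OCC=C | intermediate
8 | prop-2-en-1-yl (2S,3S)-3-ethenyl-2-methyl-5-oxopentanoate | C[C@@H]([C@@H](CC=O)C=C)C(=O)OCC=C | intermediate
9 | bromoethane | CCBr | starting material
10 | ethyltriphenylphosphonium bromide | CC[P+](c1ccccc1)(c1ccccc1)c1ccccc1.[Br-] | intermediate
11 | ethyl formate | CCOC=O | starting material
12 | ethylidenetriphenyl-λ5-phosphane (not isolated) | CC=P(c1ccccc1)(c1ccccc1)c1ccccc1 | intermediate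
13 | 2-(triphenyl-λ5-phosphanylidene)propanal | CC(C=O)=P(c1ccccc1)(c1ccccc1)c1ccccc1 | intermediate
14 | prop-2-en-1-yl (2S,3S,5E)-3-ethenyl-2,6-dimethyl-7-oxohept-5-enoate (not isolated) | C[C@@H]([C@@H](C/C=C(\C)C=O)C=C)C(=O)OCC=C | intermediate
15 | prop-2-en-1-yl (2S,3S,5E)-3-ethenyl-7-hydroxy-2,6-dimethylhept-5-enoate | C[C@@H]([C@@H](C/C=C(\C)CO)C=C)C(=O)OCC=C | intermediate
16 | prop-2-en-1-yl (2S,3S)-3-{[(2S,3S)-3-(hydroxymethyl)-3-methyloxiran-2-yl]methyl}-2-methylpent-4-enoate | C[C@@H]([C@@H](C[C@@H]1O[C@@]1(C)CO)C=C)C(=O)OCC=C | intermediate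
17 | (2S,3S)-3-{[(2S,3S)-3-(hydroxymethyl)-3-methyloxiran-2-yl]methyl}-2-methylpent-4-enoic acid (not isolated) | C[C@@H]([C@@H](C[C@@H]1O[C@@]1(C)CO)C=C)C(O)=O | intermediate
18 | (3S,4S,6R)-6-[(2S)-1,2-dihydroxypropan-2-yl]-4-ethenyl-3-methyloxan-2-one | C[C@@H]1C(=O)O[C@H](C[C@H]1C=C)[C@@](C)(O)CO | intermediate
19 | (3S,4S,6R)-6-[(2S)-1,2-bis(triethylsilyloxy)propan-2-yl]-4-ethenyl-3-methyloxan-2-one | C[C@@H]1C(=O)O[C@H](C[C@H]1C=C)[C@@](C)(O[Si](CC)(CC)CC)CO[Si](CC)(CC)CC | intermediate
20 | pent-4-yn-1-ol | C#CCCCO | starting material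
21 | dimethyl[(1E)-5-(dimethylalumanyloxy)-2-methylpent-1-en-1-yl]alumane (not isolated) | C[Al](C)/C=C(\C)CCCO[Al](C)C | intermediate
22 | (4E)-5-bromo-4-methylpent-4-en-1-ol | OCCC/C(C)=C/Br | intermediate
23 | (4E)-5-bromo-4-methylpent-4-enal | O=CCC/C(C)=C/Br | intermediate
24 | (1E)-1-bromo-2-methylhex-1-en-5-yne | C#CCC/C(C)=C/Br | intermediate
25 | lithium acetylide of 24 (not isolated) | [Li]C#CCC/C(C)=C/Br | intermediate
26 | (1E)-1-bromo-2-methylhept-1-en-5-yne | CC#CCC/C(C)=C/Br | intermediate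
27 | chlorobis(cyclopentadienyl)[(2E,6E)-7-bromo-6-methylhepta-2,6-dien-2-yl]zirconium (not isolated) | C/C(=C\CC/C(C)=C/Br)[Zr](Cl)(C1C=CC=C1)C1C=CC=C1 | intermediate
28 | (1E,5E)-1-bromo-6-iodo-2-methylhepta-1,5-diene | C/C(I)=C\CC/C(C)=C/Br | intermediate
29 | 9-BBN adduct of 19, boron on the terminal carbon (C13) of the former vinyl group (not isolated) | C[C@@H]1C(=O)O[C@H](C[C@H]1CCB1C2CCCC1CCC2)[C@@](C)(O[Si](CC)(CC)CC)CO[Si](CC)(CC)CC | intermediate
30 | (3S,4R,6R)-4-[(3E,7E)-8-bromo-3,7-dimethylocta-3,7-dien-1-yl]-3-methyl-6-[(2S)-1,2-bis(triethylsilyloxy)propan-2-yl]oxan-2-one | C[C@@H]1C(=O)O[C@H](C[C@H]1CC/C(C)=C/CC/C(C)=C/Br)[C@@](C)(O[Si](CC)(CC)CC)CO[Si](CC)(CC)CC | intermediate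
31 | (3S,4R,6R)-4-{2-[(2S,3S)-3-[(3E)-4-bromo-3-methylbut-3-en-1-yl]-2-methyloxiran-2-yl]ethyl}-3-methyl-6-[(2S)-1,2-bis(triethylsilyloxy)propan-2-yl]oxan-2-one | C[C@@H]1C(=O)O[C@H](C[C@H]1CC[C@]1(C)O[C@H]1CC/C(C)=C/Br)[C@@](C)(O[Si](CC)(CC)CC)CO[Si](CC)(CC)CC | intermediate
32 | (3S,4R,6R)-4-{2-[(2S,3S)-3-[(3E)-4-bromo-3-methylbut-3-en-1-yl]-2-methyloxiran-2-yl]ethyl}-3-methyl-6-[(2R)-1-oxo-2-(triethylsilyloxy)propan-2-yl]oxan-2-one (not isolated) | C[C@@H]1C(=O)O[C@H](C[C@H]1CC[C@]1(C)O[C@H]1CC/C(C)=C/Br)[C@@](C)(O[Si](CC)(CC)CC)C=O | intermediate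
33 | (3S,4R,6R)-4-{2-[(2S,3S)-3-[(3E)-4-bromo-3-methylbut-3-en-1-yl]-2-methyloxiran-2-yl]ethyl}-3-methyl-6-[(2S)-2-(triethylsilyloxy)but-3-en-2-yl]oxan-2-one | C[C@@H]1C(=O)O[C@H](C[C@H]1CC[C@]1(C)O[C@H]1CC/C(C)=C/Br)[C@@](C)(O[Si](CC)(CC)CC)C=C | intermediate
34 | (1R,3R,4S,7E,11S,12S,15S)-11,12-epoxy-4-(triethylsilyloxy)cembr-7-en-16,3-olide (not isolated) | C[C@@H]1C(=O)O[C@@H]2C[C@H]1CC[C@]1(C)O[C@H]1CC/C(C)=C/CC[C@]2(C)O[Si](CC)(CC)CC | intermediate
35 | (1R,3R,4S,7E,11S,12S,15S)-11,12-epoxy-4-hydroxycembr-7-en-16,3-olide | C[C@@H]1C(=O)O[C@@H]2C[C@H]1CC[C@]1(C)O[C@H]1CC/C(C)=C/CC[C@]2(C)O | intermediate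
36 | (1R,3R,4S,6E,8S,11S,12S,15S)-11,12-epoxy-8-hydroperoxy-4-hydroxycembr-6-en-16,3-olide (CNP0297487.4) | C[C@@H]1C(=O)O[C@@H]2C[C@H]1CC[C@]1(C)O[C@H]1CC[C@](C)(OO)/C=C/C[C@]2(C)O | target

**Step count**

Total step count: 20. Longest linear sequence: 13 steps (1–4, 7–10, 16–20). The ylide branch (steps 5–6) joins at step 7 and the diene branch (steps 11–15) joins at step 16.

**Three steps most likely to fail**

Step 19 (the proposed ring closure). Risks are reduction of the alkenyl bromide or of the alkene instead of coupling, slow meeting of the alkylcopper and the alkenylpalladium within one chain, and attack of NaOSiMe3 on the lactone. The fallback uses known chemistry and sets out from 33. Hydroboration of the vinyl group with 9-BBN (THF, rt) gives the B-alkyl-9-BBN adduct F1. Slow addition of F1 to Pd(dppf)Cl2/AsPh3/Cs2CO3 in DMF/THF/H2O at 50 °C (final 2 mM) effects an intramolecular B-alkyl Suzuki–Miyaura coupling at the alkenyl bromide, a known mode of sp2–sp3 macrocyclisation. This gives 34, and desilylation with Bu4NF/AcOH as in step 19 returns to the route at 35.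

Step 20 (ene hydroperoxidation). The cis effect allows hydrogen abstraction from the C19 methyl as well as from C6, and the face of attack is fixed only by the macrocycle conformation, so the wanted isomer may be a minor component. The fallback changes from a pericyclic to an ionic, regiospecific sequence and sets out from 34, isolated instead of being desilylated, because a free C4 hydroxyl would cyclise onto the seleniranium ion. PhSeBr and 2-hydroperoxy-2-methoxypropane (2,6-di-tert-butylpyridine, CH2Cl2, −78 °C) add across C7=C8 in the Markovnikov, anti sense to give the β-peroxy selenide F2. Oxidation with mCPBA at −78 °C and warming with iPr2NH triggers selenoxide syn-elimination, which can only go toward C6 because C8 bears no hydrogen, and gives the E-allylic peroxyketal F3. PPTS/MeOH followed by Bu4NF/AcOH removes the peroxyketal and the silyl ether and arrives at 36. Regiochemistry is then fixed; the face of selenium attack is still substrate-controlled and could be biased with a chiral arylselenium electrophile.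

Step 9 (epoxide-opening lactonisation). Lewis-acid activation could divert the carboxylate to the tertiary carbon C4 (7-endo), and the free epoxy alcohol can undergo Payne-type migration. The fallback sets out from 16 and replaces titanium templating by a plain SN2 opening on an O-protected epoxide. TBSCl/imidazole gives the silyl ether F4. Pd(PPh3)4/pyrrolidine then gives the epoxy acid F5. Heating its caesium salt (Cs2CO3, DMF, 60 °C) lets the carboxylate attack the secondary carbon C3 in a 6-exo fashion with inversion, giving the hydroxy lactone F6. HF·pyridine removes the silyl group and returns to the route at diol 18.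

**Further compounds**

F1 | step 19 | 9-BBN adduct of 33 (boron on C6, the terminal carbon of the former vinyl group) | C[C@@H]1C(=O)O[C@H](C[C@H]1CC[C@]1(C)O[C@H]1CC/C(C)=C/Br)[C@@](C)(O[Si](CC)(CC)CC)CCB1C2CCCC1CCC2
F2 | step 20 | (1R,3R,4S,7R,8S,11S,12S,15S)-11,12-epoxy-8-[(2-methoxypropan-2-yl)peroxy]-7-(phenylselanyl)-4-(triethylsilyloxy)cembran-16,3-olide | C[C@@H]1C(=O)O[C@@H]2C[C@H]1CC[C@]1(C)O[C@H]1CC[C@](C)(OOC(C)(C)OC)[C@H]([Se]c1ccccc1)CC[C@]2(C)O[Si](CC)(CC)CC
F3 | step 20 | (1R,3R,4S,6E,8S,11S,12S,15S)-11,12-epoxy-8-[(2-methoxypropan-2-yl)peroxy]-4-(triethylsilyloxy)cembr-6-en-16,3-olide | C[C@@H]1C(=O)O[C@@H]2C[C@H]1CC[C@]1(C)O[C@H]1CC[C@](C)(OOC(C)(C)OC)/C=C/C[C@]2(C)O[Si](CC)(CC)CC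
F4 | step 9 | prop-2-en-1-yl (2S,3S)-3-{[(2S,3S)-3-({[tert-butyl(dimethyl)silyl]oxy}methyl)-3-methyloxiran-2-yl]methyl}-2-methylpent-4-enoate | C[C@@H]([C@@H](C[C@@H]1O[C@@]1(C)CO[Si](C)(C)C(C)(C)C)C=C)C(=O)OCC=C
F5 | step 9 | (2S,3S)-3-{[(2S,3S)-3-({[tert-butyl(dimethyl)silyl]oxy}methyl)-3-methyloxiran-2-yl]methyl}-2-methylpent-4-enoic acid | C[C@@H]([C@@H](C[C@@H]1O[C@@]1(C)CO[Si](C)(C)C(C)(C)C)C=C)C(O)=O
F6 | step 9 | (3S,4S,6R)-6-[(2S)-1-{[tert-butyl(dimethyl)silyl]oxy}-2-hydroxypropan-2-yl]-4-ethenyl-3-methyloxan-2-one | C[C@@H]1C(=O)O[C@H](C[C@H]1C=C)[C@@](C)(O)CO[Si](C)(C)C(C)(C)C
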